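**Retrosynthetic overview**

1. Reading of the target: a left core, 15-oxatetracyclo[8.6.1.0(2,7).0(14,17)]heptadecahexaene (C1 = furan CH between rings B and C, C8/C9 = the two sp3 carbons of the seven-membered ring, O15, C16 = O–CH–aryl; 1S,8S,9S,16S), carries ring F on C9. Ring F is joined by an E-stilbene to C4 of a (2S,3S)-2,3-diaryl-2,3-dihydrobenzofuran (ring D). All ten phenols travel as benzyl ethers.
2. Feature on which the strategy rests: ring D bears on three neighbouring carbons the furan oxygen (C7a), the aryl-bearing C3 (on C3a) and the stilbene carbon (on C4). Ring C of the left core repeats this O/C/C pattern (O15 on C14, C1 on C17, C9 on C10).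
3. Key disconnection: the ring D–C3 and ring D–CH2 bonds are made together by inserting a 3,5-dialkoxybenzyne into the C2–C3 bond of an aroylacetate (aroyl to C3a, CH2CO2Me to C4). Ortho-debenzylation, reduction/lactonization and a chiral sulfonium-ylide [4+1] annulation then close the dihydrofuran ring to acid 20, which serves both halves.
4. Left half from 20: Friedel–Crafts acylation closes the seven-membered ring (C7–C8), α-arylation brings ring F to C9, enol triflate coupling brings the aryl group to C8, and ionic hydrogenation sets C8/C9. Right half: 20 becomes the Weinreb amide.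
5. Union: the aryllithium of the left bromide acylates the Weinreb amide; reduction, dehydration to the E-stilbene and debenzylation follow. Ring order: dihydrofuran ring (step 8, both halves), then the seven-membered ring (step 9).

Key step: step 4

Assumption: the (1R,4R,5R) antipode of isothiocineole is taken as the one whose benzylic ylide leads to the (2S,3S) series; should the sense prove opposite, the (1S,4S,5S) antipode is used in the same steps.

**Route**

Step 1
Reactants: 1 3,5-bis(benzyloxy)phenol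
Product: 2 3,5-bis(benzyloxy)-2-bromophenol
Conditions: NBS (1.0 equiv), CH2Cl2, −78 °C → rt
Reagents that add atoms: N-bromosuccinimide, O=C1CCC(=O)N1Br
Why: Electrophilic aromatic bromination of the symmetric phenol should take place at the position between OH and one benzyloxy group, which is less hindered than C4 between the two benzyloxy groups and counts twice, so that no regiochemical choice between unlike ether groups arises.

Step 2
Reactants: 2 3,5-bis(benzyloxy)-2-bromophenol
Product: 5 3,5-bis(benzyloxy)-2-(trimethylsilyl)phenyl trifluoromethanesulfonate, via silyl ether 3 (not isolated), via lithium phenoxide 4 (not isolated)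
Conditions: HN(SiMe3)2, THF, 65 °C; evaporate; n-BuLi, THF, −78 °C; Tf2O, −78 °C → rt
Reagents that add atoms: hexamethyldisilazane, C[Si](C)(C)N[Si](C)(C)C; trifluoromethanesulfonic anhydride, O=S(=O)(OS(=O)(=O)C(F)(F)F)C(F)(F)F
Why: O-silylation, bromine–lithium exchange and 1,3 O→C silyl shift (retro-Brook rearrangement) put SiMe3 on the carbon flanked by the two oxygens, and the liberated phenoxide is triflated to the ortho-silyl aryl triflate.

Step 3
Reactants: 6 methyl 3,5-bis(benzyloxy)benzoate; 7 methyl acetate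
Product: 8 methyl 3-[3,5-bis(benzyloxy)phenyl]-3-oxopropanoate
Conditions: 7, LiN(SiMe3)2 (2.2 equiv), THF, −78 °C; then 6, −78 → 0 °C; 1 M HCl
Reagents that add atoms: none
Why: Crossed Claisen condensation of the non-enolizable benzoate with the lithium enolate of methyl acetate, driven by deprotonation of the β-ketoester by the second equivalent of base.

Step 4
Reactants: 5 3,5-bis(benzyloxy)-2-(trimethylsilyl)phenyl trifluoromethanesulfonate; 8 methyl 3-[3,5-bis(benzyloxy)phenyl]-3-oxopropanoate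
Product: 11 methyl 2-[3,5-bis(benzyloxy)-2-[3,5-bis(benzyloxy)benzoyl]phenyl]acetate, via aryne 9 (not isolated), via cesium benzocyclobutenoxide 10 (not isolated)
Conditions: CsF (2.5 equiv), MeCN, 80 °C; 5 (1.25 equiv)
Reagents that add atoms: none
Why: Fluoride removes SiMe3 from 5 and triflate leaves to give aryne 9; the cesium enolate of 8 adds through carbon to the aryne carbon remote from the C3 benzyloxy group, the aryl anion formed beside that oxygen closes onto the ketone carbonyl to the benzocyclobutenoxide 10, and fragmentation of 10 moves the aroyl group onto the ring and leaves the CH2CO2Me arm on the neighbouring carbon. The closest known reaction is the aryne acyl-alkylation of β-ketoesters (formal insertion into the α-carbon–acyl bond), which is known for 3-alkoxy- and 3,5-dialkoxybenzynes. No ring of the target is closed: the four-membered ring of 10 forms by 4-exo-trig attack of the aryl anion on the carbonyl and reopens at once, and no stereocentre is made. The step must deliver regiochemistry, aroyl next to oxygen (future C3a of ring D and C17 of ring C) and acetate arm on the next carbon (future C4 and C10); the inductive effect of the C3 alkoxy group secures it by directing the nucleophile to the distal aryne carbon so that the negative charge develops ortho to oxygen. C-arylation must also win over O-arylation and over protonation of the aryl anion before ring closure, which the soft, doubly stabilised enolate in anhydrous MeCN should favour.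

Step 5
Reactants: 11 methyl 2-[3,5-bis(benzyloxy)-2-[3,5-bis(benzyloxy)benzoyl]phenyl]acetate
Product: 12 methyl 2-[5-(benzyloxy)-2-[3,5-bis(benzyloxy)benzoyl]-3-hydroxyphenyl]acetate
Conditions: MgBr2·OEt2 (3 equiv), toluene/Et2O, 70 °C; 1 M HCl
Reagents that add atoms: none
Why: MgBr2 chelates between the ketone oxygen and the ortho benzyloxy oxygen and bromide cleaves only this activated benzyl ether (chelation-controlled O-debenzylation), so the three non-chelated benzyl ethers and the ester should remain.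

Step 6
Reactants: 12 methyl 2-[5-(benzyloxy)-2-[3,5-bis(benzyloxy)benzoyl]-3-hydroxyphenyl]acetate
Product: 14 6-(benzyloxy)-1-[3,5-bis(benzyloxy)phenyl]-8-hydroxyisochroman-3-one (racemic), via hydroxy ester 13 (not isolated)
Conditions: NaBH4, THF/MeOH, 0 °C → rt; 1 M HCl; then PPTS (cat.), toluene, 60 °C
Reagents that add atoms: none
Why: Hydride reduction of the diaryl ketone gives benzhydrol 13, whose hydroxyl closes onto the neighbouring CH2CO2Me arm (6-exo-trig lactonization) to a stable isochromanone; its stereocentre is racemic and is erased in step 8.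

Step 7
Reactants: 15 (1R,4R,5R)-isothiocineole; 16 4-(benzyloxy)benzyl bromide
Product: 17 (1R,4R,5R)-6-[4-(benzyloxy)benzyl]-4,7,7-trimethyl-6-thiabicyclo[3.2.1]octan-6-ium tetrafluoroborate (benzyl group on the exo face of sulfur)
Conditions: NaBF4, CH2Cl2/H2O, rt
Reagents that add atoms: sodium tetrafluoroborate, [Na+].F[B-](F)(F)F
Why: S-alkylation of the sulfide by the benzylic bromide on its less hindered exo lone pair, with exchange of bromide for the non-nucleophilic tetrafluoroborate so that the alkylation is not reversed and a single diastereomer at sulfur should form.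

Step 8
Reactants: 14 6-(benzyloxy)-1-[3,5-bis(benzyloxy)phenyl]-8-hydroxyisochroman-3-one; 17 sulfonium tetrafluoroborate
Product: 20 2-[(2S,3S)-6-(benzyloxy)-2-[4-(benzyloxy)phenyl]-3-[3,5-bis(benzyloxy)phenyl]-2,3-dihydro-1-benzofuran-4-yl]acetic acid, via sulfonium ylide 18 (not isolated), via quinone methide carboxylate 19 (not isolated)
Conditions: Cs2CO3 (4 equiv), MeCN, 0 °C → rt; then 1 M HCl
Reagents that add atoms: none
Why: Proposed new method: deprotonation of the C8 phenol of 14 should expel the benzylic lactone carboxylate by 1,4-elimination to the o-quinone methide 19, ylide 18 adds through its unshielded face to the methide carbon and the phenoxide displaces the sulfide with inversion (5-exo-tet), so that the ylide face fixes C2 as S and the anti betaine gives the trans (3S) isomer from both enantiomers of 14; the closest known reactions are the base-mediated [4+1] annulation of o-quinone methides with sulfur ylides to trans-2,3-dihydrobenzofurans and the asymmetric epoxidations with benzylides of this sulfide, whereas a lactone as quinone methide source and this sulfide in the [4+1] mode are not established.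

Step 9
Reactants: 20 dihydrobenzofuranylacetic acid
Product: 21 (1S,16S)-4,6,12-tris(benzyloxy)-16-[4-(benzyloxy)phenyl]-15-oxatetracyclo[8.6.1.0(2,7).0(14,17)]heptadeca-2(7),3,5,10(17),11,13-hexaen-8-one
Conditions: (CF3CO)2O (3 equiv), CH2Cl2, 0 °C → rt
Reagents that add atoms: none
Why: Intramolecular Friedel–Crafts acylation through the mixed trifluoroacetic anhydride: the acyl group on the C4 arm can reach only the ortho carbon of the C3 aryl group, which is ortho and para to benzyloxy groups, and closes the seven-membered ketone as in dibenzosuberone syntheses without touching the stereocentres.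

Step 10
Reactants: 22 4-bromo-2-iodophenol
Product: 23 1-(benzyloxy)-4-bromo-2-iodobenzene
Conditions: BnBr, K2CO3, DMF, rt
Reagents that add atoms: benzyl bromide, BrCc1ccccc1
Why: Williamson etherification of the phenol.

Step 11
Reactants: 21 tetracyclic ketone; 23 1-(benzyloxy)-4-bromo-2-iodobenzene
Product: 24 (1S,16S)-4,6,12-tris(benzyloxy)-9-[2-(benzyloxy)-5-bromophenyl]-16-[4-(benzyloxy)phenyl]-15-oxatetracyclo[8.6.1.0(2,7).0(14,17)]heptadeca-2(7),3,5,10(17),11,13-hexaen-8-one (C9 epimers)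
Conditions: Pd2(dba)3 (2.5 mol%), Xantphos (6 mol%), K3PO4, toluene, 70 °C
Reagents that add atoms: none
Why: Palladium-catalysed α-arylation of the benzylic aryl ketone enolate, in which oxidative addition takes place at the C–I bond and spares the C–Br bond and the doubly benzylic product is too hindered to be arylated again; the C9 configuration is labile and is cancelled in step 12.

Step 12
Reactants: 24 α-aryl ketone
Product: 25 (1S,16S)-4,6,12-tris(benzyloxy)-9-[2-(benzyloxy)-5-bromophenyl]-16-[4-(benzyloxy)phenyl]-15-oxatetracyclo[8.6.1.0(2,7).0(14,17)]heptadeca-2(7),3,5,8,10(17),11,13-heptaen-8-yl trifluoromethanesulfonate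
Conditions: KN(SiMe3)2, THF, −78 °C; PhNTf2, −78 → 0 °C; aq. NH4Cl
Reagents that add atoms: N-phenylbis(trifluoromethanesulfonimide), O=S(=O)(N(c1ccccc1)S(=O)(=O)C(F)(F)F)C(F)(F)F
Why: The only possible enolate, stabilised by two aryl groups, is sulfonylated on oxygen to the tetrasubstituted enol triflate.

Step 13
Reactants: 25 enol triflate; 26 4-(benzyloxy)phenylboronic acid
Product: 27 (1S,16S)-4,6,12-tris(benzyloxy)-9-[2-(benzyloxy)-5-bromophenyl]-8,16-bis[4-(benzyloxy)phenyl]-15-oxatetracyclo[8.6.1.0(2,7).0(14,17)]heptadeca-2(7),3,5,8,10(17),11,13-heptaene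
Conditions: 26 (1.1 equiv), Pd(PPh3)4 (5 mol%), K3PO4, 1,4-dioxane/H2O, 60 °C
Reagents that add atoms: none
Why: Suzuki–Miyaura coupling in which the alkenyl triflate should undergo oxidative addition to the palladium catalyst faster than the electron-rich aryl bromide, so that with a slight excess of boronic acid only C8 is arylated.

Step 14
Reactants: 27 cyclic tetraarylethene
Product: 29 (1S,8S,9S,16S)-4,6,12-tris(benzyloxy)-9-[2-(benzyloxy)-5-bromophenyl]-8,16-bis[4-(benzyloxy)phenyl]-15-oxatetracyclo[8.6.1.0(2,7).0(14,17)]heptadeca-2(7),3,5,10(17),11,13-hexaene, via C8 carbenium trifluoroacetate 28 (not isolated)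
Conditions: Et3SiH (5 equiv), CF3CO2H (10 equiv), CH2Cl2, −20 → 0 °C
Reagents that add atoms: none
Why: Ionic hydrogenation: reversible protonation at C9 gives the C8 carbenium ion 28, stabilised by the 4-alkoxyphenyl group and the 2,4-dialkoxyaryl ring B, and Et3SiH transfers hydride to C8; both hydrogens should enter the pseudo-equatorial sites so that the two aryl groups end pseudo-axial on the convex face, syn to H1, where they escape allylic strain with the C6 benzyloxy group and with C11–H and where the C9 aryl group is anti to the incoming hydride, which is the (8S,9S) isomer.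

Step 15
Reactants: 20 dihydrobenzofuranylacetic acid
Product: 30 2-[(2S,3S)-6-(benzyloxy)-2-[4-(benzyloxy)phenyl]-3-[3,5-bis(benzyloxy)phenyl]-2,3-dihydro-1-benzofuran-4-yl]-N-methoxy-N-methylacetamide
Conditions: CDI, CH2Cl2, rt; then MeNHOMe·HCl, rt
Reagents that add atoms: N,O-dimethylhydroxylamine hydrochloride, CNOC.Cl
Why: Activation of the acid as its acyl imidazole and amidation to the Weinreb amide, which leaves the stereocentres untouched.

Step 16
Reactants: 29 left-core aryl bromide; 30 Weinreb amide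
Product: 32 1-[4-(benzyloxy)-3-[(1S,8S,9S,16S)-4,6,12-tris(benzyloxy)-8,16-bis[4-(benzyloxy)phenyl]-15-oxatetracyclo[8.6.1.0(2,7).0(14,17)]heptadeca-2(7),3,5,10(17),11,13-hexaen-9-yl]phenyl]-2-[(2S,3S)-6-(benzyloxy)-2-[4-(benzyloxy)phenyl]-3-[3,5-bis(benzyloxy)phenyl]-2,3-dihydro-1-benzofuran-4-yl]ethan-1-one, via aryllithium 31 (not isolated)
Conditions: t-BuLi (2.1 equiv), THF, −78 °C; then 30 (1.3 equiv), −78 → −20 °C; aq. NH4Cl
Reagents that add atoms: none
Why: Bromine–lithium exchange at −78 °C and acylation of the aryllithium by the N-methoxy-N-methylamide, whose chelated adduct holds the reaction at the ketone stage (Weinreb ketone synthesis).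

Step 17
Reactants: 32 diaryl-ethanone
Product: 33 the corresponding ethan-1-ol, ring F–CH(OH)–CH2–ring D (carbinol epimers)
Conditions: NaBH4, THF/MeOH, 0 °C; aq. NH4Cl
Reagents that add atoms: none
Why: Hydride reduction of the aryl ketone; the carbinol centre is a mixture and is removed in step 18.

Step 18
Reactants: 33 carbinol
Product: 34 (1S,8S,9S,16S)-4,6,12-tris(benzyloxy)-9-[2-(benzyloxy)-5-[(E)-2-[(2S,3S)-6-(benzyloxy)-2-[4-(benzyloxy)phenyl]-3-[3,5-bis(benzyloxy)phenyl]-2,3-dihydro-1-benzofuran-4-yl]ethenyl]phenyl]-8,16-bis[4-(benzyloxy)phenyl]-15-oxatetracyclo[8.6.1.0(2,7).0(14,17)]heptadeca-2(7),3,5,10(17),11,13-hexaene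
Conditions: Burgess reagent (methyl N-(triethylammoniosulfonyl)carbamate), toluene, 60 °C
Reagents that add atoms: none
Why: Dehydration of the 4-alkoxybenzylic alcohol through its sulfamate ester (syn elimination) towards the conjugated stilbene, E being favoured because the two aryl groups are anti in the elimination transition state, under non-acidic conditions that both dihydrobenzofurans should survive.

Step 19
Reactants: 34 decabenzyl ether
Product: 35 CNP0266373.2, (1S,8S,9S,16S)-9-[5-[(E)-2-[(2S,3S)-3-(3,5-dihydroxyphenyl)-6-hydroxy-2-(4-hydroxyphenyl)-2,3-dihydro-1-benzofuran-4-yl]ethenyl]-2-hydroxyphenyl]-8,16-bis(4-hydroxyphenyl)-15-oxatetracyclo[8.6.1.0(2,7).0(14,17)]heptadeca-2(7),3,5,10(17),11,13-hexaene-4,6,12-triol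
Conditions: BCl3 (30 equiv), pentamethylbenzene (30 equiv), CH2Cl2, −78 °C; then H2O
Reagents that add atoms: none
Why: Tenfold O-debenzylation by BCl3 with pentamethylbenzene as a non-basic trap for the benzyl cations (Friedel–Crafts scavenging) at −78 °C, conditions that should spare the stilbene and the acid-sensitive 2,3-diaryl-2,3-dihydrobenzofurans and touch no stereocentre.

**Compound list**

1 | 3,5-bis(benzyloxy)phenol | Oc1cc(OCc9ccccc9)cc(OCc9ccccc9)c1 | starting material
2 | 3,5-bis(benzyloxy)-2-bromophenol | Oc1cc(OCc9ccccc9)cc(OCc9ccccc9)c1Br | intermediate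
3 | [3,5-bis(benzyloxy)-2-bromophenoxy]trimethylsilane (not isolated) | C[Si](C)(C)Oc1cc(OCc9ccccc9)cc(OCc9ccccc9)c1Br | intermediate
4 | lithium 3,5-bis(benzyloxy)-2-(trimethylsilyl)phenoxide (not isolated) | [Li+].[O-]c1cc(OCc9ccccc9)cc(OCc9ccccc9)c1[Si](C)(C)C | intermediate
5 | 3,5-bis(benzyloxy)-2-(trimethylsilyl)phenyl trifluoromethanesulfonate | C[Si](C)(C)c1c(OCc9ccccc9)cc(OCc9ccccc9)cc1OS(=O)(=O)C(F)(F)F | intermediate
6 | methyl 3,5-bis(benzyloxy)benzoate | COC(=O)c1cc(OCc9ccccc9)cc(OCc9ccccc9)c1 | starting material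
7 | methyl acetate | COC(C)=O | starting material
8 | methyl 3-[3,5-bis(benzyloxy)phenyl]-3-oxopropanoate | COC(=O)CC(=O)c1cc(OCc9ccccc9)cc(OCc9ccccc9)c1 | intermediate
9 | 3,5-bis(benzyloxy)benzyne (not isolated) | C1(OCc9ccccc9)=CC(OCc9ccccc9)=CC#C1 | intermediate
10 | cesium 2,4-bis(benzyloxy)-8-[3,5-bis(benzyloxy)phenyl]-7-(methoxycarbonyl)bicyclo[4.2.0]octa-1,3,5-trien-8-olate (diastereomer mixture, not isolated) | [Cs+].COC(=O)C1c2cc(OCc9ccccc9)cc(OCc9ccccc9)c2C1([O-])c1cc(OCc9ccccc9)cc(OCc9ccccc9)c1 | intermediate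
11 | methyl 2-[3,5-bis(benzyloxy)-2-[3,5-bis(benzyloxy)benzoyl]phenyl]acetate | COC(=O)Cc1cc(OCc9ccccc9)cc(OCc9ccccc9)c1C(=O)c1cc(OCc9ccccc9)cc(OCc9ccccc9)c1 | intermediate
12 | methyl 2-[5-(benzyloxy)-2-[3,5-bis(benzyloxy)benzoyl]-3-hydroxyphenyl]acetate | COC(=O)Cc1cc(OCc9ccccc9)cc(O)c1C(=O)c1cc(OCc9ccccc9)cc(OCc9ccccc9)c1 | intermediate
13 | methyl 2-[5-(benzyloxy)-2-[[3,5-bis(benzyloxy)phenyl](hydroxy)methyl]-3-hydroxyphenyl]acetate (racemic, not isolated) | COC(=O)Cc1cc(OCc9ccccc9)cc(O)c1C(O)c1cc(OCc9ccccc9)cc(OCc9ccccc9)c1 | intermediate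
14 | 6-(benzyloxy)-1-[3,5-bis(benzyloxy)phenyl]-8-hydroxyisochroman-3-one (racemic) | O=C1Cc2cc(OCc9ccccc9)cc(O)c2C(O1)c1cc(OCc9ccccc9)cc(OCc9ccccc9)c1 | intermediate
15 | (1R,4R,5R)-isothiocineole, (1R,4R,5R)-4,7,7-trimethyl-6-thiabicyclo[3.2.1]octane | C[C@@H]1CC[C@@H]2C[C@H]1SC2(C)C | starting material
16 | 4-(benzyloxy)benzyl bromide | BrCc1ccc(OCc9ccccc9)cc1 | starting material
17 | (1R,4R,5R)-6-[4-(benzyloxy)benzyl]-4,7,7-trimethyl-6-thiabicyclo[3.2.1]octan-6-ium tetrafluoroborate, benzyl exo on sulfur | C[C@@H]1CC[C@@H]2C[C@H]1[S@@+](Cc1ccc(OCc9ccccc9)cc1)C2(C)C.F[B-](F)(F)F | intermediate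
18 | [4-(benzyloxy)phenyl]methylide of sulfonium 17 (not isolated) | C[C@@H]1CC[C@@H]2C[C@H]1[S@@+]([CH-]c1ccc(OCc9ccccc9)cc1)C2(C)C | intermediate
19 | cesium 2-[3-(benzyloxy)-6-[[3,5-bis(benzyloxy)phenyl]methylidene]-5-oxocyclohexa-1,3-dien-1-yl]acetate (alkene geometry not defined, not isolated) | [Cs+].[O-]C(=O)CC1=CC(OCc9ccccc9)=CC(=O)C1=Cc1cc(OCc9ccccc9)cc(OCc9ccccc9)c1 | intermediate
20 | 2-[(2S,3S)-6-(benzyloxy)-2-[4-(benzyloxy)phenyl]-3-[3,5-bis(benzyloxy)phenyl]-2,3-dihydro-1-benzofuran-4-yl]acetic acid | OC(=O)Cc1cc(OCc9ccccc9)cc2c1[C@H](c1cc(OCc9ccccc9)cc(OCc9ccccc9)c1)[C@@H](c1ccc(OCc9ccccc9)cc1)O2 | intermediate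
21 | (1S,16S)-4,6,12-tris(benzyloxy)-16-[4-(benzyloxy)phenyl]-15-oxatetracyclo[8.6.1.0(2,7).0(14,17)]heptadeca-2(7),3,5,10(17),11,13-hexaen-8-one | O=C1Cc2cc(OCc9ccccc9)cc3c2[C@H](c2cc(OCc9ccccc9)cc(OCc9ccccc9)c21)[C@@H](c1ccc(OCc9ccccc9)cc1)O3 | intermediate
22 | 4-bromo-2-iodophenol | Oc1ccc(Br)cc1I | starting material
23 | 1-(benzyloxy)-4-bromo-2-iodobenzene | Brc1ccc(OCc9ccccc9)c(I)c1 | intermediate
24 | (1S,16S)-4,6,12-tris(benzyloxy)-9-[2-(benzyloxy)-5-bromophenyl]-16-[4-(benzyloxy)phenyl]-15-oxatetracyclo[8.6.1.0(2,7).0(14,17)]heptadeca-2(7),3,5,10(17),11,13-hexaen-8-one (C9 epimers) | O=C1C(c2cc(Br)ccc2OCc9ccccc9)c2cc(OCc9ccccc9)cc3c2[C@H](c2cc(OCc9ccccc9)cc(OCc9ccccc9)c21)[C@@H](c1ccc(OCc9ccccc9)cc1)O3 | intermediate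
25 | (1S,16S)-4,6,12-tris(benzyloxy)-9-[2-(benzyloxy)-5-bromophenyl]-16-[4-(benzyloxy)phenyl]-15-oxatetracyclo[8.6.1.0(2,7).0(14,17)]heptadeca-2(7),3,5,8,10(17),11,13-heptaen-8-yl trifluoromethanesulfonate | FC(F)(F)S(=O)(=O)OC1=C(c2cc(Br)ccc2OCc9ccccc9)c2cc(OCc9ccccc9)cc3c2[C@H](c2cc(OCc9ccccc9)cc(OCc9ccccc9)c21)[C@@H](c1ccc(OCc9ccccc9)cc1)O3 | intermediate
26 | 4-(benzyloxy)phenylboronic acid | OB(O)c1ccc(OCc9ccccc9)cc1 | starting material
27 | (1S,16S)-4,6,12-tris(benzyloxy)-9-[2-(benzyloxy)-5-bromophenyl]-8,16-bis[4-(benzyloxy)phenyl]-15-oxatetracyclo[8.6.1.0(2,7).0(14,17)]heptadeca-2(7),3,5,8,10(17),11,13-heptaene | C1(c2ccc(OCc9ccccc9)cc2)=C(c2cc(Br)ccc2OCc9ccccc9)c2cc(OCc9ccccc9)cc3c2[C@H](c2cc(OCc9ccccc9)cc(OCc9ccccc9)c21)[C@@H](c1ccc(OCc9ccccc9)cc1)O3 | intermediate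
28 | (1S,9S,16S)-4,6,12-tris(benzyloxy)-9-[2-(benzyloxy)-5-bromophenyl]-8,16-bis[4-(benzyloxy)phenyl]-15-oxatetracyclo[8.6.1.0(2,7).0(14,17)]heptadeca-2(7),3,5,10(17),11,13-hexaen-8-ylium trifluoroacetate (not isolated) | O(Cc9ccccc9)c1ccc([C+]2c3c(OCc9ccccc9)cc(OCc9ccccc9)cc3[C@H]3c4c(cc(OCc9ccccc9)cc4[C@H]2c2cc(Br)ccc2OCc9ccccc9)O[C@@H]3c2ccc(OCc9ccccc9)cc2)cc1.[O-]C(=O)C(F)(F)F | intermediate
29 | (1S,8S,9S,16S)-4,6,12-tris(benzyloxy)-9-[2-(benzyloxy)-5-bromophenyl]-8,16-bis[4-(benzyloxy)phenyl]-15-oxatetracyclo[8.6.1.0(2,7).0(14,17)]heptadeca-2(7),3,5,10(17),11,13-hexaene | O(Cc9ccccc9)c1ccc([C@H]2c3c(OCc9ccccc9)cc(OCc9ccccc9)cc3[C@H]3c4c(cc(OCc9ccccc9)cc4[C@H]2c2cc(Br)ccc2OCc9ccccc9)O[C@@H]3c2ccc(OCc9ccccc9)cc2)cc1 | intermediate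
30 | 2-[(2S,3S)-6-(benzyloxy)-2-[4-(benzyloxy)phenyl]-3-[3,5-bis(benzyloxy)phenyl]-2,3-dihydro-1-benzofuran-4-yl]-N-methoxy-N-methylacetamide | CON(C)C(=O)Cc1cc(OCc9ccccc9)cc2c1[C@H](c1cc(OCc9ccccc9)cc(OCc9ccccc9)c1)[C@@H](c1ccc(OCc9ccccc9)cc1)O2 | intermediate
31 | aryllithium from 29, lithium in place of bromine on ring F (not isolated) | O(Cc9ccccc9)c1ccc([C@H]2c3c(OCc9ccccc9)cc(OCc9ccccc9)cc3[C@H]3c4c(cc(OCc9ccccc9)cc4[C@H]2c2cc([Li])ccc2OCc9ccccc9)O[C@@H]3c2ccc(OCc9ccccc9)cc2)cc1 | intermediate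
32 | ketone ring F–C(=O)–CH2–ring D, full name as in step 16 | O(Cc9ccccc9)c1ccc([C@H]2c3c(OCc9ccccc9)cc(OCc9ccccc9)cc3[C@H]3c4c(cc(OCc9ccccc9)cc4[C@H]2c2cc(C(=O)Cc4cc(OCc9ccccc9)cc5c4[C@H](c4cc(OCc9ccccc9)cc(OCc9ccccc9)c4)[C@@H](c4ccc(OCc9ccccc9)cc4)O5)ccc2OCc9ccccc9)O[C@@H]3c2ccc(OCc9ccccc9)cc2)cc1 | intermediate
33 | alcohol ring F–CH(OH)–CH2–ring D, the ethan-1-ol of 32 (carbinol epimers) | O(Cc9ccccc9)c1ccc([C@H]2c3c(OCc9ccccc9)cc(OCc9ccccc9)cc3[C@H]3c4c(cc(OCc9ccccc9)cc4[C@H]2c2cc(C(O)Cc4cc(OCc9ccccc9)cc5c4[C@H](c4cc(OCc9ccccc9)cc(OCc9ccccc9)c4)[C@@H](c4ccc(OCc9ccccc9)cc4)O5)ccc2OCc9ccccc9)O[C@@H]3c2ccc(OCc9ccccc9)cc2)cc1 | intermediate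
34 | decabenzyl ether of the target (E-stilbene), full name as in step 18 | O(Cc9ccccc9)c1ccc([C@H]2c3c(OCc9ccccc9)cc(OCc9ccccc9)cc3[C@H]3c4c(cc(OCc9ccccc9)cc4[C@H]2c2cc(/C=C/c4cc(OCc9ccccc9)cc5c4[C@H](c4cc(OCc9ccccc9)cc(OCc9ccccc9)c4)[C@@H](c4ccc(OCc9ccccc9)cc4)O5)ccc2OCc9ccccc9)O[C@@H]3c2ccc(OCc9ccccc9)cc2)cc1 | intermediate
35 | CNP0266373.2, full name as in step 19 | Oc1ccc([C@H]2c3c(O)cc(O)cc3[C@H]3c4c(cc(O)cc4[C@H]2c2cc(/C=C/c4cc(O)cc5c4[C@H](c4cc(O)cc(O)c4)[C@@H](c4ccc(O)cc4)O5)ccc2O)O[C@@H]3c2ccc(O)cc2)cc1 | target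

**Step count and risks**

Total steps: 19. Longest linear sequence: 15 steps (1 → 2 → 5 → 11 → 12 → 14 → 20 → 21 → 24 → 25 → 27 → 29 → 32 → 33 → 34 → 35).

Steps most likely to fail:

1. Step 8 (bears the label). What may go wrong: slow or incomplete release of the quinone methide from the lactone; transfer of the benzylic group from sulfur to the phenoxide or carboxylate oxygen; incomplete facial control by the ylide, or its loss through reversible deprotonation of the betaine next to sulfur, so that cis isomer or the enantiomer forms. Fallback with known chemistry, from 14: sodium 4-methylbenzenesulfinate in aqueous formic acid at 40 °C converts 14 into 2-[5-(benzyloxy)-2-[[3,5-bis(benzyloxy)phenyl](4-methylbenzenesulfonyl)methyl]-3-hydroxyphenyl]acetic acid F1, a 2-(sulfonylalkyl)phenol of the kind normally used as quinone methide source. F1, 1-[4-(benzyloxy)benzyl]thiolan-1-ium bromide F2 (from 16 and tetrahydrothiophene in acetone) and Cs2CO3 in CH2Cl2 should give, by the base-mediated sulfur-ylide [4+1] annulation, the racemic trans acid F3. F3 is resolved by crystallisation of its 1-phenylethylammonium salt F4 from ethanol (the amine used as the enantiomer whose salt with the (2S,3S) acid is the less soluble one), and acidification of F4 returns to 20.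

2. Step 14. What may go wrong: hydride transfer to the convex face of the C8 cation, or protonation of C9 from that face, giving C8 or C9 epimers; reductive opening of the benzylic C16–O15 bond in the acid. Fallback, from 24: C9 of 24 is first allowed to settle under mild base (DBU, CH2Cl2) with its aryl group pseudo-axial. 4-(Benzyloxy)phenylmagnesium bromide premixed with anhydrous CeCl3 (THF, −78 → 0 °C) then adds to the enolizable ketone to give the tertiary carbinol (1S,9S,16S)-4,6,12-tris(benzyloxy)-9-[2-(benzyloxy)-5-bromophenyl]-8,16-bis[4-(benzyloxy)phenyl]-15-oxatetracyclo[8.6.1.0(2,7).0(14,17)]heptadeca-2(7),3,5,10(17),11,13-hexaen-8-ol F5. F5 is reduced with Et3SiH and BF3·OEt2 at −78 °C, where C9 is no longer formed in the acid step and its aryl group steers hydride to the opposite face of C8; this returns to 29 and leaves out 25 and 27.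

3. Step 4. What may go wrong: protonation of the aryl anion before it closes onto the ketone (plain α-arylation of the ketoester), O-arylation of the enolate, attack at the aryne carbon beside the benzyloxy group, or self-condensation of 8 at 80 °C. Fallback, from 6: saponification (LiOH, THF/H2O) gives 3,5-bis(benzyloxy)benzoic acid F6. As its mixed trifluoroacetic anhydride ((CF3CO)2O, cat. H3PO4, CH2Cl2), F6 acylates methyl 2-[3,5-bis(benzyloxy)phenyl]acetate F7 (from commercial methyl 2-(3,5-dihydroxyphenyl)acetate, benzyl bromide and K2CO3) at the ring carbon between the acetate arm and a benzyloxy group, para to the other benzyloxy group (Friedel–Crafts acylation); the product is 11.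

Further compounds
F1 | step 8 | 2-[5-(benzyloxy)-2-[[3,5-bis(benzyloxy)phenyl](4-methylbenzenesulfonyl)methyl]-3-hydroxyphenyl]acetic acid (racemic) | OC(=O)Cc1cc(OCc9ccccc9)cc(O)c1C(c1cc(OCc9ccccc9)cc(OCc9ccccc9)c1)S(=O)(=O)c1ccc(C)cc1
F2 | step 8 | 1-[4-(benzyloxy)benzyl]thiolan-1-ium bromide | [Br-].C1CC[S+](C1)Cc1ccc(OCc9ccccc9)cc1
F3 | step 8 | racemic trans-2-[6-(benzyloxy)-2-[4-(benzyloxy)phenyl]-3-[3,5-bis(benzyloxy)phenyl]-2,3-dihydro-1-benzofuran-4-yl]acetic acid, (2S,3S) and (2R,3R) | OC(=O)Cc1cc(OCc9ccccc9)cc2c1[C@H](c1cc(OCc9ccccc9)cc(OCc9ccccc9)c1)[C@@H](c1ccc(OCc9ccccc9)cc1)O2.OC(=O)Cc1cc(OCc9ccccc9)cc2c1[C@@H](c1cc(OCc9ccccc9)cc(OCc9ccccc9)c1)[C@H](c1ccc(OCc9ccccc9)cc1)O2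
F4 | step 8 | 1-phenylethylammonium salt of acid 20 (one enantiomer of the amine, its configuration not encoded in the SMILES) | [O-]C(=O)Cc1cc(OCc9ccccc9)cc2c1[C@H](c1cc(OCc9ccccc9)cc(OCc9ccccc9)c1)[C@@H](c1ccc(OCc9ccccc9)cc1)O2.CC([NH3+])c1ccccc1
F5 | step 14 | (1S,9S,16S)-4,6,12-tris(benzyloxy)-9-[2-(benzyloxy)-5-bromophenyl]-8,16-bis[4-(benzyloxy)phenyl]-15-oxatetracyclo[8.6.1.0(2,7).0(14,17)]heptadeca-2(7),3,5,10(17),11,13-hexaen-8-ol (C8 epimers) | O(Cc9ccccc9)c1ccc(C2(O)c3c(OCc9ccccc9)cc(OCc9ccccc9)cc3[C@H]3c4c(cc(OCc9ccccc9)cc4[C@H]2c2cc(Br)ccc2OCc9ccccc9)O[C@@H]3c2ccc(OCc9ccccc9)cc2)cc1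
F6 | step 4 | 3,5-bis(benzyloxy)benzoic acid | OC(=O)c1cc(OCc9ccccc9)cc(OCc9ccccc9)c1
F7 | step 4 | methyl 2-[3,5-bis(benzyloxy)phenyl]acetate | COC(=O)Cc1cc(OCc9ccccc9)cc(OCc9ccccc9)c1
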